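**Retrosynthetic overview**

1. Ester C–O bond: target ⇒ linoleic acid + the (S)-1,3-diol (acylation of the primary hydroxyl only).
2. Diol ⇒ α-(indol-3-yl)-β-hydroxy N-acyl bornane sultam (hydride cleavage of the auxiliary).
3. Key C–C bond, indole C3 to Cα: ⇒ 6-prenylindole + N-(3-hydroxy-3-methylbutanoyl)sultam. Two nucleophilic carbons are joined by oxidising the enolate with divalent copper to an electrophilic α-acyl radical (an enolonium equivalent); the sultam sets the stereocentre in this step.
4. 6-Prenylindole ⇒ 6-bromoindole + prenylzinc bromide; acyl sultam ⇒ camphorsultam + ethyl 3-hydroxy-3-methylbutanoate.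
5. No ring is formed: the indole and the bornane sultam are bought intact.

Assumption: the copper-mediated coupling follows the facial sense of chelate-controlled alkylations of (2R)-bornane-10,2-sultam enolates (bond formation on the Cα-Re face of the Z-enolate); if the opposite sense is found, the equally available (2S)-sultam is used and nothing else changes.

**Step 1**
Reactants: 1 6-bromo-1H-indole; 2 (3-methylbut-2-en-1-yl)zinc bromide (prenylzinc bromide, 0.5 M in THF)
Product: 3 6-(3-methylbut-2-en-1-yl)-1H-indole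
Conditions: 2 (2.2 equiv), Pd(OAc)2 (2 mol %), CPhos (2-dicyclohexylphosphino-2',6'-bis(dimethylamino)biphenyl, 4 mol %), THF, rt, 12 h
Reagents that add atoms: none
Why: Linear-selective Negishi cross-coupling, in which oxidative addition of the C6–Br bond to zerovalent palladium, transmetalation from zinc and reductive elimination at the unsubstituted allyl terminus give the prenyl (not the reverse-prenyl) arene; no stereocentre is formed.

**Step 2**
Reactants: 4 (1S)-(−)-2,10-camphorsultam, i.e. (2R)-bornane-10,2-sultam; 5 ethyl 3-hydroxy-3-methylbutanoate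
Product: 6 N-(3-hydroxy-3-methylbutanoyl)-(2R)-bornane-10,2-sultam
Conditions: 5 (1.3 equiv), AlMe3 (2.5 equiv), toluene, 0 °C → 60 °C, 24 h; aq. KNaC4H4O6 (potassium sodium tartrate)
Reagents that add atoms: none
Why: Trimethylaluminium-mediated aminolysis of an ester by the sultam nitrogen (Weinreb-type acyl transfer), with the tertiary hydroxyl masked in the flask by aluminium and chelation activating the ester; the sultam stereocentres are untouched.

**Step 3**
Reactants: 6 N-(3-hydroxy-3-methylbutanoyl)-(2R)-bornane-10,2-sultam; 3 6-(3-methylbut-2-en-1-yl)-1H-indole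
Product: 9 N-[(2R)-3-hydroxy-3-methyl-2-[6-(3-methylbut-2-en-1-yl)-1H-indol-3-yl]butanoyl]-(2R)-bornane-10,2-sultam, via dilithium alkoxide-enolate 7 (not isolated), via lithium indolide 8 (not isolated)
Conditions: 3 (2.0 equiv, excess recovered), LiN(SiMe3)2 (4.4 equiv), THF, −78 → −40 °C, 30 min; then copper bis(2-ethylhexanoate) (2.0 equiv) in THF, −78 → −40 °C; aq. NH4Cl at −40 °C
Reagents that add atoms: none
Why: Proposed new method: LiN(SiMe3)2 converts 3 into lithium indolide 8 and 6 into the alkoxide–(Z)-enolate dianion 7, which, like a Fráter–Seebach dianion, can undergo neither retro-aldol cleavage nor β-elimination; divalent copper binds both anions and takes one electron from the enolate, so that its normally nucleophilic α-carbon becomes an electrophilic α-acyl radical (a one-electron enolonium equivalent) that bonds to the nucleophilic C3 of the indolide, and a second divalent copper plus loss of the C3 proton restore the indole; the bornane skeleton blocks one face of the Z-enolate, so the bond forms on the Cα-Re face and gives the 2R centre; the closest known reaction type is the copper-mediated oxidative heterocoupling of indoles with lithium enolates of N-acyl bornane sultams, here extended to a β-alkoxide enolate.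

**Step 4**
Reactants: 9 N-[(2R)-3-hydroxy-3-methyl-2-[6-(3-methylbut-2-en-1-yl)-1H-indol-3-yl]butanoyl]-(2R)-bornane-10,2-sultam
Product: 10 (2S)-3-methyl-2-[6-(3-methylbut-2-en-1-yl)-1H-indol-3-yl]butane-1,3-diol
Conditions: LiAlH4 (4 equiv), THF, 0 °C → rt; aq. KNaC4H4O6 (potassium sodium tartrate)
Reagents that add atoms: none
Why: Hydride reduction of the N-acyl sultam (its exocyclic C=O is the only carbonyl) releases the primary alcohol and the recoverable auxiliary without touching the stereocentre, whose descriptor changes from R to S only because CH2OH ranks below C(CH3)2OH.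

**Step 5**
Reactants: 10 (2S)-3-methyl-2-[6-(3-methylbut-2-en-1-yl)-1H-indol-3-yl]butane-1,3-diol; 11 linoleic acid, (9Z,12Z)-octadeca-9,12-dienoic acid
Product: 12 (2S)-3-hydroxy-3-methyl-2-[6-(3-methylbut-2-en-1-yl)-1H-indol-3-yl]butyl (9Z,12Z)-octadeca-9,12-dienoate (target)
Conditions: 11 (1.05 equiv), DCC (1.1 equiv), DMAP (0.1 equiv), CH2Cl2, 0 °C → rt, argon, dark
Reagents that add atoms: none
Why: Steglich esterification, in which the primary hydroxyl reacts far faster than the tertiary hydroxyl and the non-deprotonated indole N–H, while the neutral conditions leave the skipped (Z,Z)-diene, the prenyl group and the stereocentre unchanged.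

**Compound list**

1 | 6-bromo-1H-indole | Brc1ccc2cc[nH]c2c1 | starting material
2 | (3-methylbut-2-en-1-yl)zinc bromide | CC(C)=CC[Zn]Br | starting material
3 | 6-(3-methylbut-2-en-1-yl)-1H-indole | CC(C)=CCc1ccc2cc[nH]c2c1 | intermediate
4 | (1S)-(−)-2,10-camphorsultam, (2R)-bornane-10,2-sultam | CC1(C)[C@@H]2CC[C@]13CS(=O)(=O)N[C@@H]3C2 | starting material
5 | ethyl 3-hydroxy-3-methylbutanoate | CCOC(=O)CC(C)(C)O | starting material
6 | N-(3-hydroxy-3-methylbutanoyl)-(2R)-bornane-10,2-sultam | CC1(C)[C@@H]2CC[C@]13CS(=O)(=O)N(C(=O)CC(C)(C)O)[C@@H]3C2 | intermediate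
7 | dilithium (Z)-alkoxide-enolate of 6 | [Li+].[Li+].CC1(C)[C@@H]2CC[C@]13CS(=O)(=O)N(/C([O-])=C/C(C)(C)[O-])[C@@H]3C2 | intermediate
8 | lithium 6-(3-methylbut-2-en-1-yl)indol-1-ide | [Li+].CC(C)=CCc1ccc2cc[n-]c2c1 | intermediate
9 | N-[(2R)-3-hydroxy-3-methyl-2-[6-(3-methylbut-2-en-1-yl)-1H-indol-3-yl]butanoyl]-(2R)-bornane-10,2-sultam | CC1(C)[C@@H]2CC[C@]13CS(=O)(=O)N(C(=O)[C@H](c4c[nH]c5cc(CC=C(C)C)ccc45)C(C)(C)O)[C@@H]3C2 | intermediate
10 | (2S)-3-methyl-2-[6-(3-methylbut-2-en-1-yl)-1H-indol-3-yl]butane-1,3-diol | OC[C@H](c1c[nH]c2cc(CC=C(C)C)ccc12)C(C)(C)O | intermediate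
11 | linoleic acid, (9Z,12Z)-octadeca-9,12-dienoic acid | CCCCC/C=C\C/C=C\CCCCCCCC(=O)O | starting material
12 | (2S)-3-hydroxy-3-methyl-2-[6-(3-methylbut-2-en-1-yl)-1H-indol-3-yl]butyl (9Z,12Z)-octadeca-9,12-dienoate | CCCCC/C=C\C/C=C\CCCCCCCC(=O)OC[C@H](c1c[nH]c2cc(CC=C(C)C)ccc12)C(C)(C)O | target

**Totals**

Total step count: 5. Longest linear sequence: 4 steps (steps 1, 3, 4, 5 from 6-bromoindole, or steps 2, 3, 4, 5 from the sultam).

**Steps most likely to fail**

Step 3 (key coupling). The free tertiary alkoxide may bind copper unproductively, and the product alkoxide may suffer retro-aldol cleavage before the cold quench. The level and sense of diastereoselection are also untested for this substrate. The fallback sets out from 6 and comes back at 10; it replaces the dianion by a protected monoanion at the cost of two steps. Compound 6 is silylated (Et3SiOTf, 2,6-lutidine, CH2Cl2, −78 °C) to N-[3-methyl-3-(triethylsilyloxy)butanoyl]-(2R)-bornane-10,2-sultam F1. Its lithium enolate (3.3 equiv LiN(SiMe3)2 in total) is coupled with 3 and copper bis(2-ethylhexanoate) as above to give N-[(2R)-3-methyl-2-[6-(3-methylbut-2-en-1-yl)-1H-indol-3-yl]-3-(triethylsilyloxy)butanoyl]-(2R)-bornane-10,2-sultam F2. LiAlH4 in THF then gives (2S)-3-methyl-2-[6-(3-methylbut-2-en-1-yl)-1H-indol-3-yl]-3-(triethylsilyloxy)butan-1-ol F3, and Bu4NF in THF removes the silyl group to give 10.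

Step 2 (acyl transfer). The hindered, β-hydroxylated ester may react slowly with the aluminium amide or lose water on heating. The fallback sets out from 4 and comes back at 6; it builds the acyl chain by C–C bond formation instead of acyl transfer. Compound 4 is N-acetylated (NaH, AcCl, toluene, 0 °C → rt) to N-acetyl-(2R)-bornane-10,2-sultam F4. Its lithium enolate (LiN(SiMe3)2, THF, −78 °C) adds to acetone in an aldol reaction and gives 6 after a cold quench; no stereocentre is created.

Step 4 (reductive cleavage). The carbonyl is flanked by a fully substituted α-carbon, and the basic hydride medium could trigger retro-aldol cleavage or α-epimerisation. The fallback sets out from 9 and comes back at 10; it separates cleavage from reduction. LiOH and H2O2 in THF–water at 0 °C hydrolyse 9 to (2R)-3-hydroxy-3-methyl-2-[6-(3-methylbut-2-en-1-yl)-1H-indol-3-yl]butanoic acid F5, which is reduced with LiAlH4 in THF (0 → 50 °C) to 10.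

**Further compounds**

F1 | step 3 | N-[3-methyl-3-(triethylsilyloxy)butanoyl]-(2R)-bornane-10,2-sultam | CC1(C)[C@@H]2CC[C@]13CS(=O)(=O)N(C(=O)CC(C)(C)O[Si](CC)(CC)CC)[C@@H]3C2
F2 | step 3 | N-[(2R)-3-methyl-2-[6-(3-methylbut-2-en-1-yl)-1H-indol-3-yl]-3-(triethylsilyloxy)butanoyl]-(2R)-bornane-10,2-sultam | CC1(C)[C@@H]2CC[C@]13CS(=O)(=O)N(C(=O)[C@H](c4c[nH]c5cc(CC=C(C)C)ccc45)C(C)(C)O[Si](CC)(CC)CC)[C@@H]3C2
F3 | step 3 | (2S)-3-methyl-2-[6-(3-methylbut-2-en-1-yl)-1H-indol-3-yl]-3-(triethylsilyloxy)butan-1-ol | OC[C@H](c1c[nH]c2cc(CC=C(C)C)ccc12)C(C)(C)O[Si](CC)(CC)CC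
F4 | step 2 | N-acetyl-(2R)-bornane-10,2-sultam | CC1(C)[C@@H]2CC[C@]13CS(=O)(=O)N(C(C)=O)[C@@H]3C2
F5 | step 4 | (2R)-3-hydroxy-3-methyl-2-[6-(3-methylbut-2-en-1-yl)-1H-indol-3-yl]butanoic acid | OC(=O)[C@H](c1c[nH]c2cc(CC=C(C)C)ccc12)C(C)(C)O
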